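A direct plan would build ring A as acetophenone A1, 1-(2-hydroxy-3,4,5,6-tetramethoxyphenyl)ethan-1-one, by two rounds of formylation, Baeyer–Villiger oxidation and methylation followed by a Fries acylation. It would condense A1 with aldehyde A2, 2,4-bis(benzyloxy)-5-methoxybenzaldehyde, to chalcone A3, close ring C oxidatively to the benzyl-protected flavone A4, and hydrogenolyse A4 to the target. Its weakest points would be:
- The stepwise oxygenation and acylation of ring A would spend five steps to add one oxygen and one acetyl group to a ring that is bought almost complete.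
- The Claisen–Schmidt condensation of A1 with A2 would ask a ketone flanked by OH and OMe to react with an ortho-alkoxy aldehyde in concentrated KOH over days, with retro-aldol and Cannizzaro loss of both A1 and A2.
- The iodine/DMSO ring closure of A3 at 120 °C would fall on the most precious intermediate, where HI could cleave the 5-OMe or the benzyl ethers and iodinate the electron-rich ring B; the hydrogenolysis of A4 after it would have to be stopped by gas uptake to spare the C2–C3 double bond.

**Plan of the new route**
The retrosynthesis cuts C2–C1' (Negishi coupling of a 2-zincated chromone with a ring B iodide) and then the two ring A bonds C8–C8a and C4a–C5. This leads back to 4H-pyran-4-one (ring C, bought) and dimethyl squarate.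
The enabling feature is that C5, C6, C7 and C8 of ring A carry four contiguous oxygens and map onto the four carbons of dimethyl squarate: the enol ether carbons give C6–OMe and C7–OMe, the carbonyl carbons give C5–O and C8–O. C8a=C4a is the C2=C3 bond of the pyranone, whose C2–H is the acidic one.
The rings arise in the order C (bought), A (benzannulation), B (attached last). No penta-oxygenated benzene is elaborated stepwise, no chalcone is made, and no oxidative ring closure or hydrogenolysis is run on late material.

Key step: step 1

Remark: 4H-pyran-4-one, dimethyl squarate and 4-methoxybenzene-1,3-diol are taken to be catalogue chemicals; the target is achiral, so no configuration has to be set.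

**Ring C to rings A and C**

Step 1
Reactants: 1 4H-pyran-4-one; 2 dimethyl squarate (3,4-dimethoxycyclobut-3-ene-1,2-dione)
Product: 7 5,8-dihydroxy-6,7-dimethoxy-4H-chromen-4-one, via 2-lithio-4H-pyran-4-one 3 (not isolated), via cyclobutenone carbinol 4 (not isolated), via dienylketene 5 (not isolated), via 4aH-dienone 6 (not isolated)
Conditions: LiTMP (1.15 equiv, from 2,2,6,6-tetramethylpiperidine and n-BuLi), THF, −78 °C, 1 added slowly; 2 (1.2 equiv), −78 °C; aq NH4Cl, −78 °C to rt; then crude 4, degassed toluene, 110 °C, Ar
Reagents that add atoms: none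
Why: LiTMP should remove the C2–H of 1, the vinylic proton next to the ring oxygen and the most acidic one, as in the 2-lithiation of chromones, and lithio species 3 should add 1,2 to one of the two equivalent carbonyl groups of 2 at −78 °C to give carbinol 4 (bond C8–C8a). On heating, 4 should undergo conrotatory 4π-electrocyclic ring opening in which the hydroxyl group rotates outward, so that dienylketene 5 carries the pyranone C2=C3 bond cis to the ketene. A 6π-electrocyclisation then joins the ketene carbon to pyranone C3 (bond C4a–C5, closure of the six-membered carbocycle, ring A), and dienone 6 tautomerises to the aromatic hydroquinone 7; the closest known reaction type is the Moore ring expansion of 4-alkenyl- and 4-heteroaryl-4-hydroxycyclobutenones to annulated hydroquinones. The carbinol carbon of 4 and C4a of 6 are transient stereocentres that are erased on aromatisation, so no configuration has to be controlled. The selectivities needed are C2 over C3 metalation (C2–H is the more acidic site when no Lewis acid sits on the carbonyl group, and C2 and C6 are equivalent by symmetry), 1,2- over 1,4-addition to 2 (kinetic at low temperature) and inward rotation of the pyranonyl group (secured by the outward preference of the donor OH).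

Step 2
Reactants: 7 5,8-dihydroxy-6,7-dimethoxy-4H-chromen-4-one
Product: 8 5,6,7,8-tetramethoxy-4H-chromen-4-one
Conditions: Me2SO4 (5 equiv), K2CO3 (6 equiv), acetone, reflux, N2
Reagents that add atoms: dimethyl sulfate, COS(=O)(=O)OC
Why: In this double Williamson O-methylation the free 8-OH should react first and the hydrogen-bonded 5-OH should follow under reflux with excess reagent, as is usual for 5-hydroxychromones, while anhydrous carbonate in acetone should leave the pyranone ring closed.

**Ring B fragment**

Step 3
Reactants: 9 4-methoxybenzene-1,3-diol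
Product: 10 1-methoxy-2,4-bis(methoxymethoxy)benzene
Conditions: NaH (2.5 equiv), MOMCl (2.5 equiv), DMF, 0 °C to rt
Reagents that add atoms: chloromethyl methyl ether, COCCl
Why: This Williamson etherification of both phenoxides installs acetal protecting groups that should withstand the organozinc coupling and later come off with dilute acid, to which aryl methyl ethers are inert.

Step 4
Reactants: 10 1-methoxy-2,4-bis(methoxymethoxy)benzene
Product: 11 1-iodo-5-methoxy-2,4-bis(methoxymethoxy)benzene
Conditions: NIS (1.05 equiv), MeCN, 0 °C to rt, dark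
Reagents that add atoms: N-iodosuccinimide, O=C1CCC(=O)N1I
Why: This electrophilic aromatic iodination should go to the only position that is para to one OMOM and ortho to the other, since the position between the two OMOM groups is shielded and the one beside OMe is activated by a single ortho oxygen.

**Union and completion**

Step 5
Reactants: 8 5,6,7,8-tetramethoxy-4H-chromen-4-one; 11 1-iodo-5-methoxy-2,4-bis(methoxymethoxy)benzene
Product: 13 2-[5-methoxy-2,4-bis(methoxymethoxy)phenyl]-5,6,7,8-tetramethoxy-4H-chromen-4-one, via chromon-2-ylzinc chloride 12 (not isolated)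
Conditions: TMPZnCl·LiCl (1.2 equiv; TMP = 2,2,6,6-tetramethylpiperidide), THF, 25 °C; then 11 (0.9 equiv), Pd(OAc)2 (2 mol %), SPhos (4 mol %), THF, 50 °C
Reagents that add atoms: none
Why: In this deprotonative zincation and Negishi cross-coupling the hindered zinc amide should remove the C2–H of 8 (the vinylic proton next to the ring oxygen, as in the C2-zincation of chromones), zinc reagent 12 should neither open nor attack the pyranone, and coupling with iodide 11 on zerovalent palladium formed in the flask should make the C2–C1' bond.

Step 6
Reactants: 13 2-[5-methoxy-2,4-bis(methoxymethoxy)phenyl]-5,6,7,8-tetramethoxy-4H-chromen-4-one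
Product: 14 2-(2,4-dihydroxy-5-methoxyphenyl)-5,6,7,8-tetramethoxy-4H-chromen-4-one (CNP0237834.0)
Conditions: HCl (2 M aq), MeOH, 50 °C
Reagents that add atoms: none
Why: Acid-catalysed acetal cleavage (transacetalisation to methanol) should remove both MOM groups, while the five aryl methyl ethers, the 5-OMe beside the carbonyl group included, need Lewis or strong Brønsted acids and should stay.

**Compound list**
1 | 4H-pyran-4-one | O=c1ccocc1 | starting material
2 | dimethyl squarate (3,4-dimethoxycyclobut-3-ene-1,2-dione) | COC1=C(OC)C(=O)C1=O | starting material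
3 | 2-lithio-4H-pyran-4-one | [Li]c1cc(=O)cco1 | intermediate
4 | 4-hydroxy-2,3-dimethoxy-4-(4-oxo-4H-pyran-2-yl)cyclobut-2-en-1-one (racemic) | COC1=C(OC)C(O)(c2cc(=O)cco2)C1=O | intermediate
5 | (3Z)-4-hydroxy-2,3-dimethoxy-4-(4-oxo-4H-pyran-2-yl)buta-1,3-dien-1-one | O=C=C(OC)/C(OC)=C(/O)c1cc(=O)cco1 | intermediate
6 | 8-hydroxy-6,7-dimethoxy-4aH-chromene-4,5-dione (racemic) | O=C1C=COC2=C(O)C(OC)=C(OC)C(=O)C12 | intermediate
7 | 5,8-dihydroxy-6,7-dimethoxy-4H-chromen-4-one | O=c1ccoc2c(O)c(OC)c(OC)c(O)c12 | intermediate
8 | 5,6,7,8-tetramethoxy-4H-chromen-4-one | O=c1ccoc2c(OC)c(OC)c(OC)c(OC)c12 | intermediate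
9 | 4-methoxybenzene-1,3-diol | COc1ccc(O)cc1O | starting material
10 | 1-methoxy-2,4-bis(methoxymethoxy)benzene | COCOc1ccc(OC)c(OCOC)c1 | intermediate
11 | 1-iodo-5-methoxy-2,4-bis(methoxymethoxy)benzene | COCOc1cc(OCOC)c(OC)cc1I | intermediate
12 | (5,6,7,8-tetramethoxy-4-oxo-4H-chromen-2-yl)zinc chloride (as its LiCl complex) | Cl[Zn]c1cc(=O)c2c(OC)c(OC)c(OC)c(OC)c2o1 | intermediate
13 | 2-[5-methoxy-2,4-bis(methoxymethoxy)phenyl]-5,6,7,8-tetramethoxy-4H-chromen-4-one | COCOc1cc(OCOC)c(OC)cc1-c1cc(=O)c2c(OC)c(OC)c(OC)c(OC)c2o1 | intermediate
14 | 2-(2,4-dihydroxy-5-methoxyphenyl)-5,6,7,8-tetramethoxy-4H-chromen-4-one (achiral) | COc1cc(-c2cc(=O)c3c(OC)c(OC)c(OC)c(OC)c3o2)c(O)cc1O | target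

Total step count: 6. Longest linear sequence: 4 steps (steps 1, 2, 5, 6; the ring B branch, steps 3, 4, 5, 6, is equally long).

**Steps most likely to fail**

Step 1. The lithiated pyranone may add in conjugate fashion to pyranone that is not yet deprotonated, or open, before it meets the squarate; the ring expansion may also be diverted to a furanone by addition of the hydroxyl group to the ketene. The fallback sets out from 2 and carries ring C at a lower oxidation level, where the lithium reagent has no electrophilic site. Commercial 3,4-dihydro-2H-pyran would be lithiated with t-BuLi (THF, −78 to 0 °C) to 6-lithio-3,4-dihydro-2H-pyran F1, a classic α-alkoxyvinyllithium. Addition of F1 to 2 at −78 °C and NH4Cl quench would give 4-(3,4-dihydro-2H-pyran-6-yl)-4-hydroxy-2,3-dimethoxycyclobut-2-en-1-one F2. Thermolysis of F2 in toluene at 110 °C would give 6,7-dimethoxychromane-5,8-diol F3 by the same ring expansion. Methylation of F3 (Me2SO4, K2CO3, acetone, N2) would give 5,6,7,8-tetramethoxychromane F4. Benzylic oxidation of F4 at C4 (DDQ, dioxane/H2O) would give 5,6,7,8-tetramethoxychroman-4-one F5. Dehydrogenation of F5 (2-iodoxybenzoic acid, DMSO, 80 °C) would bring the sequence back to the route at 8.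

Step 5. Part of the zincation may go to C3, helped by chelation of the metal between 5-OMe and the carbonyl oxygen, and lead to ring opening; oxidative addition of the electron-rich, ortho-substituted iodide may be slow enough for protodezincation and homocoupling to win. The fallback sets out from 11 and 8 and replaces C–H metalation by conjugate addition. Iodine–magnesium exchange on 11 (iPrMgCl·LiCl, THF, −20 °C), B(OMe)3 and aqueous work-up would give [5-methoxy-2,4-bis(methoxymethoxy)phenyl]boronic acid F6. Conjugate addition of F6 to chromone 8 under catalysis by divalent palladium (Pd(OCOCF3)2, 2,2'-bipyridine, aqueous dichloroethane, 60 °C) would give racemic 2-[5-methoxy-2,4-bis(methoxymethoxy)phenyl]-5,6,7,8-tetramethoxychroman-4-one F7. Dehydrogenation of F7 with DDQ in dioxane would erase the stereocentre and return to the route at 13.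

Step 2. Under base and traces of air the hydroquinone may be oxidised to the quinone, the hydrogen-bonded 5-OH may be methylated incompletely, and the 2,3-unsubstituted pyranone may be opened. The fallback sets out from 1 and 2 and puts one methyl group on before ring A exists, so that no hydroquinone is formed. The lithium alkoxide of 4 would be alkylated in the flask with methyl triflate (1 equiv, −78 to 0 °C) to 2,3,4-trimethoxy-4-(4-oxo-4H-pyran-2-yl)cyclobut-2-en-1-one F8. Thermolysis of F8 in toluene would give 5-hydroxy-6,7,8-trimethoxy-4H-chromen-4-one F9. The single remaining phenol of F9 would be methylated without base (MeI, Ag2O, CHCl3) to return to the route at 8.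

**Further compounds**
F1 | step 1 | 6-lithio-3,4-dihydro-2H-pyran | [Li]C1=CCCCO1
F2 | step 1 | 4-(3,4-dihydro-2H-pyran-6-yl)-4-hydroxy-2,3-dimethoxycyclobut-2-en-1-one (racemic) | COC1=C(OC)C(O)(C2=CCCCO2)C1=O
F3 | step 1 | 6,7-dimethoxychromane-5,8-diol | COc1c(OC)c(O)c2OCCCc2c1O
F4 | step 1 | 5,6,7,8-tetramethoxychromane | COc1c(OC)c(OC)c2OCCCc2c1OC
F5 | step 1 | 5,6,7,8-tetramethoxychroman-4-one | COc1c(OC)c(OC)c2OCCC(=O)c2c1OC
F6 | step 5 | [5-methoxy-2,4-bis(methoxymethoxy)phenyl]boronic acid | COCOc1cc(OCOC)c(OC)cc1B(O)O
F7 | step 5 | 2-[5-methoxy-2,4-bis(methoxymethoxy)phenyl]-5,6,7,8-tetramethoxychroman-4-one (racemic) | COCOc1cc(OCOC)c(OC)cc1C1CC(=O)c2c(OC)c(OC)c(OC)c(OC)c2O1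
F8 | step 2 | 2,3,4-trimethoxy-4-(4-oxo-4H-pyran-2-yl)cyclobut-2-en-1-one (racemic) | COC1=C(OC)C(OC)(c2cc(=O)cco2)C1=O
F9 | step 2 | 5-hydroxy-6,7,8-trimethoxy-4H-chromen-4-one | O=c1ccoc2c(OC)c(OC)c(OC)c(O)c12
A1 | direct plan | 1-(2-hydroxy-3,4,5,6-tetramethoxyphenyl)ethan-1-one | CC(=O)c1c(O)c(OC)c(OC)c(OC)c1OC
A2 | direct plan | 2,4-bis(benzyloxy)-5-methoxybenzaldehyde | COc1cc(C=O)c(OCc2ccccc2)cc1OCc1ccccc1
A3 | direct plan | (E)-3-[2,4-bis(benzyloxy)-5-methoxyphenyl]-1-(2-hydroxy-3,4,5,6-tetramethoxyphenyl)prop-2-en-1-one | COc1cc(/C=C/C(=O)c2c(O)c(OC)c(OC)c(OC)c2OC)c(OCc2ccccc2)cc1OCc1ccccc1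
A4 | direct plan | 2-[2,4-bis(benzyloxy)-5-methoxyphenyl]-5,6,7,8-tetramethoxy-4H-chromen-4-one | COc1cc(-c2cc(=O)c3c(OC)c(OC)c(OC)c(OC)c3o2)c(OCc2ccccc2)cc1OCc1ccccc1
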